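**Plan**
1. Retrosynthesis: the interflavan C4–C8 bond is cut first, which leaves two copies of one benzyl-protected (2R,3R)-2,3-cis-flavan-3-ol (12). In 12, ring C is cut at O1–C8a and at C2–C3, and ring A goes back to 1,3,5-trifluorobenzene.
2. Enabling feature: in ring A, C8a is ortho to C4a, and O-5 and O-7 are both meta to C8a. A temporary carbonyl at C4 therefore acidifies C3–H and also activates a C8a–F bond for ipso attack, so a benzoyl unit (O1=C2–Ph) can be stitched between C3 and C8a in one operation.
3. Forward order: ring A ether 3 → aryl methoxymethyl ketone 5 → ring C closed as the 3-methoxyflavone 8 (C4 carbonyl and trigonal C2/C3 as helpers) → helpers removed to give the racemic flavan-3-one 11.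
4. Stereochemistry: C2 and C3 of both units are set together by one dynamic kinetic resolution of 11 (catalyst control at C3, cis by substrate control, C2 epimerising through the enol). C4 of the upper unit is set by attack on the planar flavan-4-yl cation anti to the C3 hydroxyl.
5. Endgame: part of 12 is oxidised at C4 to the electrophile 14, joined to C8 of a second molecule of 12, and the four benzyl ethers are removed.

Key step: step 3

Assumption (remark on the chemistry): in step 5 the catalyst is taken to place the benzylic C4 methylene next to its η6-arene and the branched C2 away from it, and the ligand enantiomer meant is the one with which hydride reaches the Si face of C3=O.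

**Step 1**
Reactants: 1 1,3,5-trifluorobenzene; 2 benzyl alcohol (2.1 equiv)
Product: 3 1,3-bis(benzyloxy)-5-fluorobenzene
Conditions: NaH, NMP, 0 °C then 100 °C
Reagents that add atoms: none
Why: two successive nucleophilic aromatic substitutions (SNAr) by sodium benzyloxide on the mutually meta-activated C–F bonds should stop at the bis-ether, because each alkoxy group lowers the electrophilicity of the ring.

**Step 2**
Reactants: 3 1,3-bis(benzyloxy)-5-fluorobenzene; 4 N,2-dimethoxy-N-methylacetamide
Product: 5 1-[2,4-bis(benzyloxy)-6-fluorophenyl]-2-methoxyethan-1-one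
Conditions: n-BuLi, THF, −78 °C; then 4, −78 °C; AcOH quench at −78 °C, aq NH4Cl
Reagents that add atoms: none
Why: n-BuLi should remove the most acidic ring proton, the one flanked by F and OBn (directed ortho-metalation), and the aryllithium, kept at −78 °C to prevent loss of LiF, should be acylated once through the chelated tetrahedral intermediate of the Weinreb ketone synthesis.

**Step 3**
Reactants: 5 1-[2,4-bis(benzyloxy)-6-fluorophenyl]-2-methoxyethan-1-one; 6 benzoyl chloride
Product: 8 5,7-bis(benzyloxy)-3-methoxy-2-phenyl-4H-chromen-4-one (3-methoxyflavone), via diketone enolate 7 (not isolated)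
Conditions: LiN(SiMe3)2 (2.2 equiv), THF, −78 °C; 6, −78 to 0 °C; then DMF added, THF distilled off, 90 °C
Reagents that add atoms: none
Why: LiN(SiMe3)2 forms the chelated lithium enolate of 5, whose C3 is benzoylated by 6 to give the 1,3-diketone 7 as its enolate (Claisen-type C-acylation, C2–C3 bond); on heating in DMF the benzoyl-derived enolate oxygen adds to the fluorine-bearing C8a, which the ortho C4 carbonyl activates, and loss of fluoride from the Meisenheimer intermediate gives the aromatic 4-pyranone (intramolecular SNAr, O1–C8a bond). The closest known reaction type is the formation of flavones and chromones from 1-(2-halophenyl)-1,3-diketones by base-mediated O-arylation. Ring C closes as a six-membered ring by addition–elimination at an sp2 carbon (formally 6-exo-trig with respect to the C8a=C8 π bond); closure through the other enolate oxygen or through C3 would need a four-membered ring and is excluded. No stereocentre is created, since C2 and C3 are left trigonal on purpose so that both can be set later in a single step. The selectivity needed is C- over O-acylation and ipso attack at C8a: the first is secured by the chelated enolate and the excess base, under which any enol benzoate can pass its acyl group on to give the stabilised diketonate, and the second by the single C–F bond, which the 5- and 7-benzyloxy groups (both meta to C8a) do not deactivate.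

**Step 4**
Reactants: 8 5,7-bis(benzyloxy)-3-methoxy-2-phenyl-4H-chromen-4-one
Product: 11 rac-5,7-bis(benzyloxy)-2-phenylchroman-3-one, via flavylium ion 9 (not isolated), via enol ether 10 (not isolated)
Conditions: LiAlH4–AlCl3 (1:1), Et2O–THF, −20 to 0 °C; then 1 M aq HCl, THF, rt, under argon
Reagents that add atoms: water O
Why: chloroalane should add hydride to the C4 carbonyl, ionise the C4–O–Al bond to the 3-methoxyflavylium ion 9 and reduce it to the enol ether 10 (mixed-hydride deoxygenation of a vinylogous ester; hydride addition at C2 would give the isomeric C3=C4 enol ether), and dilute acid should then protonate C2 to the methoxy-stabilised oxocarbenium ion at C3 and hydrolyse it, so that either enol ether converges on ketone 11 with C2 racemic.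

**Step 5**
Reactants: 11 rac-5,7-bis(benzyloxy)-2-phenylchroman-3-one
Product: 12 (2R,3R)-5,7-bis(benzyloxy)-2-phenylchroman-3-ol (2,3-cis)
Conditions: RuCl(TsDPEN)(p-cymene) (2 mol%, enantiomer giving the (2R,3R)-alcohol), HCO2H–Et3N (5:2), EtOAc, 35 °C
Reagents that add atoms: none
Why: Noyori asymmetric transfer hydrogenation with dynamic kinetic resolution: C2–H of 11 is benzylic, α to oxygen and α to the ketone, so the enantiomers should interconvert through the enol in Et3N faster than they are reduced, while the catalyst should deliver hydride to the Si face of C3=O (sets 3R) and, adding to the face remote from the C2 phenyl, should select the (2R)-ketone and give the 2,3-cis alcohol.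

**Step 6**
Reactants: 12 (2R,3R)-5,7-bis(benzyloxy)-2-phenylchroman-3-ol; 13 2-ethoxyethanol (5 equiv)
Product: 14 (2R,3R,4S)-5,7-bis(benzyloxy)-4-(2-ethoxyethoxy)-2-phenylchroman-3-ol (3,4-trans)
Conditions: DDQ (1.5 equiv), CH2Cl2, rt
Reagents that add atoms: none
Why: DDQ should abstract hydride from C4, the benzylic position activated by the ortho and para ether oxygens of ring A, and the alcohol should trap the flavan-4-yl cation from the face anti to the C3 hydroxyl and C2 phenyl (benzylic oxidative etherification).

**Step 7**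
Reactants: 14 (2R,3R,4S)-5,7-bis(benzyloxy)-4-(2-ethoxyethoxy)-2-phenylchroman-3-ol; 12 (2R,3R)-5,7-bis(benzyloxy)-2-phenylchroman-3-ol (4 equiv, excess recovered)
Product: 15 tetra-O-benzyl dimer, (2R,3R,4R)-5,7-bis(benzyloxy)-2-phenylchroman-3-ol joined through C4 to C8 of (2R,3R)-5,7-bis(benzyloxy)-2-phenylchroman-3-ol
Conditions: TMSOTf (0.2 equiv), CH2Cl2, −78 to −40 °C; aq NaHCO3
Reagents that add atoms: none
Why: TMSOTf should ionise the C4 ether of 14 to the same cation, which C8 of 12 (ortho to O-1 and O-7, para to O-5, less hindered than C6) should attack anti to the C3 hydroxyl in a Friedel–Crafts alkylation, giving the 3,4-trans 4→8 bond whatever the C4 configuration of 14, while the excess of 12 suppresses further alkylation of the product.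

**Step 8**
Reactants: 15 tetra-O-benzyl dimer
Product: 16 target, (2R,3R)-3,5,7-trihydroxyflavan-(4β→8)-(2R,3R)-3,5,7-trihydroxyflavan
Conditions: H2 (1 atm), Pd(OH)2/C, THF–MeOH–H2O, rt
Reagents that add atoms: none
Why: hydrogenolysis of the four benzyl aryl ethers under neutral conditions should leave the acid-labile interflavan bond, the two benzylic C2–O1 bonds and all five stereocentres untouched.

**Compound list**
1 | 1,3,5-trifluorobenzene | Fc1cc(F)cc(F)c1 | starting material
2 | benzyl alcohol | OCc1ccccc1 | starting material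
3 | 1,3-bis(benzyloxy)-5-fluorobenzene | Fc1cc(OCc2ccccc2)cc(OCc2ccccc2)c1 | intermediate
4 | N,2-dimethoxy-N-methylacetamide | COCC(=O)N(C)OC | starting material
5 | 1-[2,4-bis(benzyloxy)-6-fluorophenyl]-2-methoxyethan-1-one | COCC(=O)c1c(F)cc(OCc2ccccc2)cc1OCc1ccccc1 | intermediate
6 | benzoyl chloride | O=C(Cl)c1ccccc1 | starting material
7 | 1-[2,4-bis(benzyloxy)-6-fluorophenyl]-2-methoxy-3-phenylpropane-1,3-dione (lithium enolate in the flask) | COC(C(=O)c1ccccc1)C(=O)c1c(F)cc(OCc2ccccc2)cc1OCc1ccccc1 | intermediate
8 | 5,7-bis(benzyloxy)-3-methoxy-2-phenyl-4H-chromen-4-one | COc1c(-c2ccccc2)oc2cc(OCc3ccccc3)cc(OCc3ccccc3)c2c1=O | intermediate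
9 | 5,7-bis(benzyloxy)-3-methoxy-2-phenylchromenylium ion (chloroaluminate ion pair, drawn as chloride) | COc1cc2c(OCc3ccccc3)cc(OCc3ccccc3)cc2[o+]c1-c1ccccc1.[Cl-] | intermediate
10 | 5,7-bis(benzyloxy)-3-methoxy-2-phenyl-4H-chromene | COC1=C(c2ccccc2)Oc2cc(OCc3ccccc3)cc(OCc3ccccc3)c2C1 | intermediate
11 | rac-5,7-bis(benzyloxy)-2-phenylchroman-3-one | O=C1Cc2c(OCc3ccccc3)cc(OCc3ccccc3)cc2OC1c1ccccc1 | intermediate
12 | (2R,3R)-5,7-bis(benzyloxy)-2-phenylchroman-3-ol | C(c1ccccc1)Oc1cc(OCc2ccccc2)c2c(c1)O[C@H](c1ccccc1)[C@H](O)C2 | intermediate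
13 | 2-ethoxyethanol | CCOCCO | starting material
14 | (2R,3R,4S)-5,7-bis(benzyloxy)-4-(2-ethoxyethoxy)-2-phenylchroman-3-ol | C(c1ccccc1)Oc1cc(OCc2ccccc2)c2c(c1)O[C@H](c1ccccc1)[C@H](O)[C@H]2OCCOCC | intermediate
15 | tetra-O-benzyl dimer, upper unit (2R,3R,4R), lower unit (2R,3R), C4→C8 | C(c1ccccc1)Oc1cc(OCc2ccccc2)c2c(c1)O[C@H](c1ccccc1)[C@H](O)[C@H]2c1c(OCc2ccccc2)cc(OCc2ccccc2)c2c1O[C@H](c1ccccc1)[C@H](O)C2 | intermediate
16 | (2R,3R)-3,5,7-trihydroxyflavan-(4β→8)-(2R,3R)-3,5,7-trihydroxyflavan, upper C4 (R) | Oc1cc(O)c2c(c1)O[C@H](c1ccccc1)[C@H](O)[C@H]2c1c(O)cc(O)c2c1O[C@H](c1ccccc1)[C@H](O)C2 | target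

**Step count and risks**
Total steps: 8. Longest linear sequence: 8 (steps 1 to 8; compound 12 enters step 7 a second time as the nucleophile).

Step 4 (deoxygenation and hydrolysis). What may go wrong: cleavage of the peri C5 benzyl ether by the Lewis-acidic aluminium species, or, in the acid stage, protonation of the enol ether at C3 instead of C2 followed by hydrolytic opening of ring C. The fallback sets out from 8 and comes back at 11. Conjugate reduction of 8 with LiBH(s-Bu)3 (THF, −78 °C) should give 5,7-bis(benzyloxy)-3-methoxy-2-phenylchroman-4-one F1 as racemic diastereomers. NaBH4 (MeOH–THF, 0 °C) should reduce it to 5,7-bis(benzyloxy)-3-methoxy-2-phenylchroman-4-ol F2. TsOH in wet THF should ionise F2 at C4 (cation stabilised by ring A) and eliminate to 5,7-bis(benzyloxy)-3-methoxy-2-phenyl-2H-chromene F3. The enol ether double bond of F3 lies between C3 and C4, so hydrolysis in the same flask can only lead to 11.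

Step 5 (dynamic kinetic resolution). What may go wrong: insufficient facial discrimination by the catalyst, or reduction outrunning epimerisation at C2, which would lower the enantiomeric purity or let the trans isomer through. The fallback sets out from 11 and comes back at 12. LiBH(s-Bu)3 (THF, −78 °C) should give rac-cis-5,7-bis(benzyloxy)-2-phenylchroman-3-ol F4 by attack anti to the phenyl group. Esterification with (S)-2-methoxy-2-phenylacetic acid (EDC, catalytic DMAP, CH2Cl2, 0 °C) should give the diastereomeric esters, the (2R,3R)-ester F5 and the (2S,3S)-ester F6, to be separated by chromatography or crystallisation. K2CO3 in MeOH should then release 12 from F5.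

Step 7 (interflavan coupling). What may go wrong: self-condensation of the electrophile through its own C8, further alkylation of the dimer (oligomerisation), and competing attack through C6. The fallback sets out from 12 and comes back at 16, using a removable bromine cap on the electrophilic half. NBS (CH2Cl2, −78 °C) should brominate 12 at C8 to (2R,3R)-5,7-bis(benzyloxy)-8-bromo-2-phenylchroman-3-ol F7. DDQ with 13 should give its 3,4-trans 4-(2-ethoxyethoxy) ether F8, which can no longer act as a nucleophile. TMSOTf-promoted coupling with about one equivalent of 12 should give the 8-bromo tetra-O-benzyl dimer F9. H2 over Pd(OH)2/C with Et3N should remove the bromine and the four benzyl groups together to give 16.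

**Further compounds**
F1 | step 4 | 5,7-bis(benzyloxy)-3-methoxy-2-phenylchroman-4-one (racemic, cis/trans) | COC1C(c2ccccc2)Oc2cc(OCc3ccccc3)cc(OCc3ccccc3)c2C1=O
F2 | step 4 | 5,7-bis(benzyloxy)-3-methoxy-2-phenylchroman-4-ol (racemic diastereomers) | COC1C(c2ccccc2)Oc2cc(OCc3ccccc3)cc(OCc3ccccc3)c2C1O
F3 | step 4 | rac-5,7-bis(benzyloxy)-3-methoxy-2-phenyl-2H-chromene | COC1=Cc2c(OCc3ccccc3)cc(OCc3ccccc3)cc2OC1c1ccccc1
F4 | step 5 | rac-cis-5,7-bis(benzyloxy)-2-phenylchroman-3-ol (both enantiomers drawn) | C(c1ccccc1)Oc1cc(OCc2ccccc2)c2c(c1)O[C@H](c1ccccc1)[C@H](O)C2.C(c1ccccc1)Oc1cc(OCc2ccccc2)c2c(c1)O[C@@H](c1ccccc1)[C@@H](O)C2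
F5 | step 5 | (2R,3R)-5,7-bis(benzyloxy)-2-phenylchroman-3-yl (S)-2-methoxy-2-phenylacetate | C(c1ccccc1)Oc1cc(OCc2ccccc2)c2c(c1)O[C@H](c1ccccc1)[C@H](OC(=O)[C@@H](OC)c1ccccc1)C2
F6 | step 5 | (2S,3S)-5,7-bis(benzyloxy)-2-phenylchroman-3-yl (S)-2-methoxy-2-phenylacetate | C(c1ccccc1)Oc1cc(OCc2ccccc2)c2c(c1)O[C@@H](c1ccccc1)[C@@H](OC(=O)[C@@H](OC)c1ccccc1)C2
F7 | step 7 | (2R,3R)-5,7-bis(benzyloxy)-8-bromo-2-phenylchroman-3-ol | C(c1ccccc1)Oc1cc(OCc2ccccc2)c2c(c1Br)O[C@H](c1ccccc1)[C@H](O)C2
F8 | step 7 | (2R,3R)-5,7-bis(benzyloxy)-8-bromo-4-(2-ethoxyethoxy)-2-phenylchroman-3-ol (3,4-trans) | C(c1ccccc1)Oc1cc(OCc2ccccc2)c2c(c1Br)O[C@H](c1ccccc1)[C@H](O)[C@H]2OCCOCC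
F9 | step 7 | 8-bromo tetra-O-benzyl dimer (bromine on C8 of the upper unit, 3,4-trans C4→C8 bond) | C(c1ccccc1)Oc1cc(OCc2ccccc2)c2c(c1Br)O[C@H](c1ccccc1)[C@H](O)[C@H]2c1c(OCc2ccccc2)cc(OCc2ccccc2)c2c1O[C@H](c1ccccc1)[C@H](O)C2
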